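## Retrosynthetic overview

- The target is (2S)-5,7-dihydroxy-4'-methoxy-8,3'-diprenylflavanone; the last operations are O4'-methylation and removal of a 7-O-MOM group.
- The strategy rests on where the two C-prenyl groups sit: C8 of ring A is para to the C5 oxygen and C3' of ring B is ortho to the C4' oxygen. The C8–CH2 and C3'–CH2 bonds are therefore cut back to a 5-O-prenyl ether and a 4'-O-(1,1-dimethylallyl) ether.
- Both O-to-C transfers are run in one flask: an ortho-Claisen shift on ring B, and a Claisen shift to C6 followed by a Cope shift to C8 on ring A.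
- The bis-ether is assembled on (S)-naringenin by 7-O-MOM protection, 4'-O-propargylation with semi-hydrogenation, and 5-O-Mitsunobu prenylation.
- No ring is formed in the route: rings A, B and C and the C2 stereocentre all come from naringenin.

Key step: step 5

Assumption: (2S)-naringenin is bought as the enantiomerically enriched natural isomer; its ee is checked by chiral HPLC on receipt and C2 integrity is re-checked after each step that uses an amine base.

## Route

Step 1
Reactants: 1 (S)-naringenin
Product: 2 (2S)-5-hydroxy-2-(4-hydroxyphenyl)-7-(methoxymethoxy)chroman-4-one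
Conditions: MOMCl (1.05 equiv), i-Pr2NEt (1.2 equiv), THF, 0 °C → rt
Reagents that add atoms: chloromethyl methyl ether (MOMCl), COCCl
Why: O-alkylation of a phenoxide (Williamson type): the 7-OH, para to the C4 carbonyl, is the most acidic phenol and the only one appreciably ionised by the hindered amine, while the 5-OH is held in a hydrogen bond to C4=O and the 4'-OH stays largely protonated.

Step 2
Reactants: 2 (2S)-5-hydroxy-2-(4-hydroxyphenyl)-7-(methoxymethoxy)chroman-4-one; 3 3-chloro-3-methylbut-1-yne
Product: 4 (2S)-5-hydroxy-7-(methoxymethoxy)-2-[4-(2-methylbut-3-yn-2-yloxy)phenyl]chroman-4-one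
Conditions: 3 (1.3 equiv), DBU (1.5 equiv), CuCl2·2H2O (1 mol %), MeCN, −5 to 0 °C
Reagents that add atoms: none
Why: Copper-catalysed propargylic etherification of a phenol, in which the phenoxide captures a copper acetylide/allenylidene species at the tertiary carbon; only the free 4'-phenoxide is nucleophilic, the hydrogen-bonded 5-OH stays inert, and low temperature with short contact with DBU is chosen to keep ring C closed.

Step 3
Reactants: 4 (2S)-5-hydroxy-7-(methoxymethoxy)-2-[4-(2-methylbut-3-yn-2-yloxy)phenyl]chroman-4-one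
Product: 5 (2S)-5-hydroxy-7-(methoxymethoxy)-2-[4-(2-methylbut-3-en-2-yloxy)phenyl]chroman-4-one
Conditions: H2 (1 atm), Pd/CaCO3 poisoned with Pb(OAc)2 (Lindlar catalyst), quinoline, EtOAc, rt; concentrated below 30 °C
Reagents that add atoms: none
Why: Lindlar semi-hydrogenation stops at the terminal alkene and leaves the aryl ketone, the benzylic C2–O bond and the MOM acetal untouched; the tertiary allyl ether is kept cold so that it does not rearrange before it is wanted.

Step 4
Reactants: 5 (2S)-5-hydroxy-7-(methoxymethoxy)-2-[4-(2-methylbut-3-en-2-yloxy)phenyl]chroman-4-one; 6 prenol (3-methylbut-2-en-1-ol)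
Product: 7 (2S)-7-(methoxymethoxy)-5-(3-methylbut-2-enyloxy)-2-[4-(2-methylbut-3-en-2-yloxy)phenyl]chroman-4-one
Conditions: PPh3, DIAD, THF, 0 °C → rt (kept below 25 °C)
Reagents that add atoms: none
Why: Mitsunobu etherification: the hydrogen-bonded 5-OH resists base/halide alkylation but is acidic enough to protonate the betaine, and its phenoxide attacks the primary carbon of the prenyloxyphosphonium ion (SN2, no allylic transposition) under neutral conditions below the onset of the ring-B Claisen shift.

Step 5
Reactants: 7 (2S)-7-(methoxymethoxy)-5-(3-methylbut-2-enyloxy)-2-[4-(2-methylbut-3-en-2-yloxy)phenyl]chroman-4-one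
Product: 10 (2S)-5-hydroxy-2-[4-hydroxy-3-(3-methylbut-2-enyl)phenyl]-7-(methoxymethoxy)-8-(3-methylbut-2-enyl)chroman-4-one, via C6 reverse-prenyl dienone 8 (not isolated), via 8-prenyl ring-B allyl ether 9 (not isolated)
Conditions: Eu(fod)3 (10 mol %), PhCl, 65 °C, then 100 °C, Ar, sealed tube
Reagents that add atoms: none
Why: Trivalent europium chelated between the C4 carbonyl and O5 accelerates a [3,3] ortho-Claisen shift of the 5-O-prenyl group to C6 (the other ortho carbon, C4a, is blocked), giving dienone 8 with a 1,1-dimethylallyl group on an sp3 C6. A Cope [3,3] shift through C6–C7=C8 then carries the allyl unit to C8 with a second allylic inversion, which restores the linear prenyl group, and enolisation gives the chelated 5-hydroxy compound 9. On further heating the ring-B 1,1-dimethylallyl ether undergoes an ortho-Claisen shift to C3' (the two ortho carbons are equivalent) and tautomerises to the 3'-prenylphenol 10. The closest known reaction types are the Eu(fod)3-promoted para-Claisen–Cope rearrangement of 5-O-prenylflavanones and the aromatic Claisen rearrangement of aryl 1,1-dimethylallyl ethers. No ring is closed and no lasting stereocentre is made (the sp3 C6 of 8 is transient); C2 is not part of either pericyclic array and the medium is neutral. The selectivity needed is C8 over C6: the congested quaternary carbon at C6, flanked by C5=O and the 7-OMOM group, together with a dry aprotic medium without proton shuttles, should let the Cope shift outrun enolisation of 8.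

Step 6
Reactants: 10 (2S)-5-hydroxy-2-[4-hydroxy-3-(3-methylbut-2-enyl)phenyl]-7-(methoxymethoxy)-8-(3-methylbut-2-enyl)chroman-4-one
Product: 11 (2S)-5-hydroxy-2-[4-methoxy-3-(3-methylbut-2-enyl)phenyl]-7-(methoxymethoxy)-8-(3-methylbut-2-enyl)chroman-4-one
Conditions: TMSCHN2 (2 M in hexanes), i-Pr2NEt, MeCN–MeOH (9:1), rt
Reagents that add atoms: trimethylsilyldiazomethane, C[Si](C)(C)C=[N+]=[N-]
Why: Aoyama–Shioiri O-methylation with a diazoalkane (diazomethane released by methanolysis of the silyl reagent): only the free 4'-phenol protonates the reagent and is methylated, the 5-OH being locked in its hydrogen bond to C4=O, and no strong base is present that could open ring C.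

Step 7
Reactants: 11 (2S)-5-hydroxy-2-[4-methoxy-3-(3-methylbut-2-enyl)phenyl]-7-(methoxymethoxy)-8-(3-methylbut-2-enyl)chroman-4-one
Product: 12 (2S)-5,7-dihydroxy-2-[4-methoxy-3-(3-methylbut-2-enyl)phenyl]-8-(3-methylbut-2-enyl)chroman-4-one
Conditions: HCl (3 M aq), MeOH, 45 °C, stopped at full conversion
Reagents that add atoms: none
Why: Acid-catalysed acetal solvolysis (MOM ether cleavage) passes the methoxymethyl unit to methanol; mild acid and moderate temperature are chosen so that the freed 7-OH does not add to the neighbouring C8 prenyl alkene and C2 is not epimerised.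

## Compound list

1 | (S)-naringenin, (2S)-5,7-dihydroxy-2-(4-hydroxyphenyl)chroman-4-one | O=C1C[C@@H](c2ccc(O)cc2)Oc2cc(O)cc(O)c12 | starting material
2 | (2S)-5-hydroxy-2-(4-hydroxyphenyl)-7-(methoxymethoxy)chroman-4-one | Oc1ccc([C@@H]2CC(=O)c3c(O)cc(OCOC)cc3O2)cc1 | intermediate
3 | 3-chloro-3-methylbut-1-yne | C#CC(C)(C)Cl | starting material
4 | (2S)-5-hydroxy-7-(methoxymethoxy)-2-[4-(2-methylbut-3-yn-2-yloxy)phenyl]chroman-4-one | C#CC(C)(C)Oc1ccc([C@@H]2CC(=O)c3c(O)cc(OCOC)cc3O2)cc1 | intermediate
5 | (2S)-5-hydroxy-7-(methoxymethoxy)-2-[4-(2-methylbut-3-en-2-yloxy)phenyl]chroman-4-one | C=CC(C)(C)Oc1ccc([C@@H]2CC(=O)c3c(O)cc(OCOC)cc3O2)cc1 | intermediate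
6 | prenol (3-methylbut-2-en-1-ol) | CC(C)=CCO | starting material
7 | (2S)-7-(methoxymethoxy)-5-(3-methylbut-2-enyloxy)-2-[4-(2-methylbut-3-en-2-yloxy)phenyl]chroman-4-one | C=CC(C)(C)Oc1ccc([C@@H]2CC(=O)c3c(OCC=C(C)C)cc(OCOC)cc3O2)cc1 | intermediate
8 | (2S)-7-(methoxymethoxy)-6-(2-methylbut-3-en-2-yl)-2-[4-(2-methylbut-3-en-2-yloxy)phenyl]-2,3-dihydro-4H-chromene-4,5(6H)-dione (C6 dienone, C6 configuration not defined) | C=CC(C)(C)Oc1ccc([C@@H]2CC(=O)C3=C(O2)C=C(OCOC)C(C(C)(C)C=C)C3=O)cc1 | intermediate
9 | (2S)-5-hydroxy-7-(methoxymethoxy)-8-(3-methylbut-2-enyl)-2-[4-(2-methylbut-3-en-2-yloxy)phenyl]chroman-4-one | C=CC(C)(C)Oc1ccc([C@@H]2CC(=O)c3c(O)cc(OCOC)c(CC=C(C)C)c3O2)cc1 | intermediate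
10 | (2S)-5-hydroxy-2-[4-hydroxy-3-(3-methylbut-2-enyl)phenyl]-7-(methoxymethoxy)-8-(3-methylbut-2-enyl)chroman-4-one | Oc1ccc([C@@H]2CC(=O)c3c(O)cc(OCOC)c(CC=C(C)C)c3O2)cc1CC=C(C)C | intermediate
11 | (2S)-5-hydroxy-2-[4-methoxy-3-(3-methylbut-2-enyl)phenyl]-7-(methoxymethoxy)-8-(3-methylbut-2-enyl)chroman-4-one | COc1ccc([C@@H]2CC(=O)c3c(O)cc(OCOC)c(CC=C(C)C)c3O2)cc1CC=C(C)C | intermediate
12 | (2S)-5,7-dihydroxy-2-[4-methoxy-3-(3-methylbut-2-enyl)phenyl]-8-(3-methylbut-2-enyl)chroman-4-one | COc1ccc([C@@H]2CC(=O)c3c(O)cc(O)c(CC=C(C)C)c3O2)cc1CC=C(C)C | target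

Total step count: 7
Longest linear sequence: 7 steps (1 → 2 → 4 → 5 → 7 → 10 → 11 → 12)

## Steps most likely to fail

**Step 5 (key step).** The ring-A relay may stop at C6 if dienone 8 enolises before the Cope shift. The two shifts may also need different temperature windows, so that prolonged heating with the Lewis acid lets the freed ortho-prenylphenols add to their alkenes. The fallback separates the two shifts and sets out from 5. Heating 5 in toluene at 110 °C (thermal ortho-Claisen shift, no Lewis acid) should give (2S)-5-hydroxy-2-[4-hydroxy-3-(3-methylbut-2-enyl)phenyl]-7-(methoxymethoxy)chroman-4-one F1. Methylation of its 4'-OH with TMSCHN2/i-Pr2NEt in MeCN–MeOH should give (2S)-5-hydroxy-2-[4-methoxy-3-(3-methylbut-2-enyl)phenyl]-7-(methoxymethoxy)chroman-4-one F2. Mitsunobu reaction of F2 with prenol 6 (PPh3, DIAD, THF) should give (2S)-2-[4-methoxy-3-(3-methylbut-2-enyl)phenyl]-7-(methoxymethoxy)-5-(3-methylbut-2-enyloxy)chroman-4-one F3. Eu(fod)3 in CHCl3 at 60 °C then has to run only the ring-A Claisen–Cope relay, at the temperature established for 5-O-prenylflavanones, and the product is compound 11, where the route is rejoined before step 7.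

**Step 2.** DBU acting on the 4'-phenoxide may reversibly open ring C (C2–O1 cleavage towards the chalcone), which would erode the C2 configuration, and some alkylation at O5 may compete. The fallback sets out from 2 and needs no added base. 2-Methylbut-3-en-2-ol is converted with Boc2O (n-BuLi, THF) into tert-butyl 2-methylbut-3-en-2-yl carbonate F4. Tsuji–Trost O-allylation of 2 with this carbonate and Pd(PPh3)4 in THF at 0 °C → rt should deliver the tertiary (branched) aryl ether by attack of the phenoxide at the more substituted allyl terminus. This gives compound 5 directly, so steps 2 and 3 are replaced by one operation and the route is rejoined at 5.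

**Step 7.** Under protic acid the liberated 7-OH may add across the C8 prenyl double bond (chroman ring closure), or the prenyl alkenes may be hydrated. The fallback sets out from 11 and avoids Brønsted acid by silyl transfer. TMSOTf with 2,2'-bipyridyl in MeCN at 0 °C should convert the aryl MOM ether into (2S)-5-hydroxy-2-[4-methoxy-3-(3-methylbut-2-enyl)phenyl]-8-(3-methylbut-2-enyl)-7-(trimethylsilyloxy)chroman-4-one F5. Addition of water to the same flask hydrolyses the silyl ether and gives compound 12.

## Further compounds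

F1 | step 5 | (2S)-5-hydroxy-2-[4-hydroxy-3-(3-methylbut-2-enyl)phenyl]-7-(methoxymethoxy)chroman-4-one | Oc1ccc([C@@H]2CC(=O)c3c(O)cc(OCOC)cc3O2)cc1CC=C(C)C
F2 | step 5 | (2S)-5-hydroxy-2-[4-methoxy-3-(3-methylbut-2-enyl)phenyl]-7-(methoxymethoxy)chroman-4-one | COc1ccc([C@@H]2CC(=O)c3c(O)cc(OCOC)cc3O2)cc1CC=C(C)C
F3 | step 5 | (2S)-2-[4-methoxy-3-(3-methylbut-2-enyl)phenyl]-7-(methoxymethoxy)-5-(3-methylbut-2-enyloxy)chroman-4-one | COc1ccc([C@@H]2CC(=O)c3c(OCC=C(C)C)cc(OCOC)cc3O2)cc1CC=C(C)C
F4 | step 2 | tert-butyl 2-methylbut-3-en-2-yl carbonate | C=CC(C)(C)OC(=O)OC(C)(C)C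
F5 | step 7 | (2S)-5-hydroxy-2-[4-methoxy-3-(3-methylbut-2-enyl)phenyl]-8-(3-methylbut-2-enyl)-7-(trimethylsilyloxy)chroman-4-one | COc1ccc([C@@H]2CC(=O)c3c(O)cc(O[Si](C)(C)C)c(CC=C(C)C)c3O2)cc1CC=C(C)C
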